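**Strategy.** The cyclopentane (C1 = aryl-bearing quaternary carbon, C2 = CHMe, C3 = C(=CHBr), C4, C5) is disconnected at C4–C5 and C2–C3. The C5–C1–C2 unit is stored in a cyclopropane fused to a lactone that ties the phenol oxygen to the carbon destined to become the C2 methyl group; a propargyl reagent brings C4, C3 and the bromomethylidene carbon. In one flask, organocopper opening of the cyclopropane at C5 and bromine-atom-transfer 5-exo-dig closure from C2 form both bonds and the E-bromoalkene. The step exploits the 1,3-relation of C5 and C2 across C1 and the cis relation of aryl and C2-methyl, which the cis-fused lactone enforces.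

Key step: step 6

Assumption: the catalyst enantiomer in step 5 is whichever delivers (1aS,7bS)-7; the C1–C5 ring labels above are used in all steps.

Step 1
Reactants: 1 1-(2-hydroxy-4-methylphenyl)ethan-1-one
Product: 2 1-(5-bromo-2-hydroxy-4-methylphenyl)ethan-1-one
Conditions: NBS, MeCN, 0 °C to rt
Reagents that add atoms: N-bromosuccinimide, O=C1CCC(=O)N1Br
Why: Electrophilic aromatic bromination should go para to the hydroxyl group, because the other activated position lies between OH and CH3 and is hindered.

Step 2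
Reactants: 2 1-(5-bromo-2-hydroxy-4-methylphenyl)ethan-1-one
Product: 3 4-bromo-5-methyl-2-(prop-1-en-2-yl)phenol
Conditions: Ph3PCH3Br, KOtBu (2.2 equiv each), THF, 0 °C to rt
Reagents that add atoms: methyltriphenylphosphonium bromide, C[P+](c1ccccc1)(c1ccccc1)c1ccccc1.[Br-]
Why: Wittig methylenation with excess ylide should tolerate the phenoxide and give the 1,1-disubstituted alkene.

Step 3
Reactants: 3 4-bromo-5-methyl-2-(prop-1-en-2-yl)phenol; 4 3-(tert-butoxy)-3-oxopropanoic acid
Product: 5 1-[4-bromo-5-methyl-2-(prop-1-en-2-yl)phenyl] 3-tert-butyl propanedioate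
Conditions: DCC, DMAP (cat.), CH2Cl2, 0 °C to rt
Reagents that add atoms: none
Why: Steglich esterification of the phenol with the malonic half-ester should install the tether that later becomes the lactone.

Step 4
Reactants: 5 1-[4-bromo-5-methyl-2-(prop-1-en-2-yl)phenyl] 3-tert-butyl propanedioate
Product: 6 1-[4-bromo-5-methyl-2-(prop-1-en-2-yl)phenyl] 3-tert-butyl 2-diazopropanedioate
Conditions: 4-acetamidobenzenesulfonyl azide, Et3N, MeCN, 0 °C to rt
Reagents that add atoms: 4-acetamidobenzenesulfonyl azide, CC(=O)Nc1ccc(cc1)S(=O)(=O)N=[N+]=[N-]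
Why: Regitz diazo transfer to the acidic malonate CH2 should give the diazomalonate.

Step 5
Reactants: 6 1-[4-bromo-5-methyl-2-(prop-1-en-2-yl)phenyl] 3-tert-butyl 2-diazopropanedioate
Product: 7 tert-butyl (1aS,7bS)-6-bromo-5,7b-dimethyl-2-oxo-1,7b-dihydrocyclopropa[c]chromene-1a(2H)-carboxylate
Conditions: Rh2(PTTL)4 (1 mol %), CH2Cl2, slow addition, −20 °C to rt
Reagents that add atoms: none
Why: Rhodium-carbene intramolecular cyclopropanation of the 1,1-disubstituted alkene (a known reaction of unsaturated diazomalonates) should close lactone and cyclopropane together, the chiral carboxylate ligands choosing the alkene face and so the configuration of C7b (future C1), with C1a following because only the cis-fused bicycle can form.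

Step 6
Reactants: 7 tert-butyl (1aS,7bS)-6-bromo-5,7b-dimethyl-2-oxo-1,7b-dihydrocyclopropa[c]chromene-1a(2H)-carboxylate
Product: 10 tert-butyl (3E,3aR,9bS)-8-bromo-3-(bromomethylidene)-7,9b-dimethyl-4-oxo-1,2,3,9b-tetrahydrocyclopenta[c]chromene-3a(4H)-carboxylate, via bromomagnesium enolate 8 (not isolated), via tertiary bromide 9 (not isolated)
Conditions: H2C=C=CHMgBr, CuBr·SMe2 (1.1 equiv each), THF, −40 to 0 °C; then NBS, −78 °C; then tris(2-pyridylmethyl)amine (10 mol %), 40 °C
Reagents that add atoms: allenylmagnesium bromide, C=C=C[Mg]Br; N-bromosuccinimide, O=C1CCC(=O)N1Br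
Why: Proposed new method: the organocopper reagent should open the doubly activated cyclopropane by attack of its γ-carbon at the CH2 group (C5), the only SN2-accessible carbon because C7b is quaternary and the lactone holds the C1a–C7b bond in the arene plane where it cannot ionise, giving the C4–C5 bond and enolate 8; NBS then brominates 8 to 9, and cuprous bromide with the amine ligand abstracts that bromine so that the C2 radical closes onto the alkyne (C2–C3 bond) and the vinyl radical takes bromine back. The closest known reaction types are homoconjugate addition of organocuprates to cyclopropane-1,1-dicarboxylates, ring-opening/Conia-ene annulation of such cyclopropanes with propargyl amines, and copper-catalysed atom-transfer radical cyclisation of 2-halo-1,3-dicarbonyl compounds onto alkynes. The cyclopentane closes in the 5-exo-dig mode. The new stereocentre C3a (future C2) should form only cis-fused, because the three-atom tether hangs from C9b on one face of the planar radical. The step needs propargyl rather than allenyl transfer, which rests on the γ-selectivity typical of allenyl metals, and E geometry, which rests on bromine delivery to the rapidly inverting vinyl radical from the side away from the quaternary C3a and its two carbonyl groups.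

Step 7
Reactants: 10 tert-butyl (3E,3aR,9bS)-8-bromo-3-(bromomethylidene)-7,9b-dimethyl-4-oxo-1,2,3,9b-tetrahydrocyclopenta[c]chromene-3a(4H)-carboxylate
Product: 12 (3E,3aR,9bR)-8-bromo-3-(bromomethylidene)-7,9b-dimethyl-2,3,3a,9b-tetrahydrocyclopenta[c]chromen-4(1H)-one, via carboxylic acid 11 (not isolated)
Conditions: TFA, CH2Cl2, rt; concentrate; toluene, 110 °C
Reagents that add atoms: none
Why: Acidolysis of the tert-butyl ester and thermal decarboxylation of the malonic-type acid through the lactone carbonyl should give an enol whose protonation (or later epimerisation through the enol) leads to the cis-fused lactone, so that C3a (future C2) carries the carbonyl carbon cis to the aryl group.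

Step 8
Reactants: 12 (3E,3aR,9bR)-8-bromo-3-(bromomethylidene)-7,9b-dimethyl-2,3,3a,9b-tetrahydrocyclopenta[c]chromen-4(1H)-one
Product: 14 4-bromo-2-[(1R,2R,3E)-3-(bromomethylidene)-1,2-dimethylcyclopentyl]-5-methylphenol, via triethylsilyl ether 13 (not isolated)
Conditions: Et3SiH (excess), B(C6F5)3 (5 mol %), CH2Cl2, rt; then TBAF, THF, 0 °C
Reagents that add atoms: none
Why: B(C6F5)3-catalysed exhaustive hydrosilane reduction of a carboxylic ester to a methyl group should turn the lactone carbonyl into the C2 methyl group and release the phenol as its silyl ether, which fluoride cleaves, without touching a stereocentre.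

**Compound list**
1 | 1-(2-hydroxy-4-methylphenyl)ethan-1-one | CC(=O)c1ccc(C)cc1O | starting material
2 | 1-(5-bromo-2-hydroxy-4-methylphenyl)ethan-1-one | CC(=O)c1cc(Br)c(C)cc1O | intermediate
3 | 4-bromo-5-methyl-2-(prop-1-en-2-yl)phenol | CC(=C)c1cc(Br)c(C)cc1O | intermediate
4 | 3-(tert-butoxy)-3-oxopropanoic acid | CC(C)(C)OC(=O)CC(=O)O | starting material
5 | 1-[4-bromo-5-methyl-2-(prop-1-en-2-yl)phenyl] 3-tert-butyl propanedioate | CC(=C)c1cc(Br)c(C)cc1OC(=O)CC(=O)OC(C)(C)C | intermediate
6 | 1-[4-bromo-5-methyl-2-(prop-1-en-2-yl)phenyl] 3-tert-butyl 2-diazopropanedioate | CC(=C)c1cc(Br)c(C)cc1OC(=O)C(=[N+]=[N-])C(=O)OC(C)(C)C | intermediate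
7 | tert-butyl (1aS,7bS)-6-bromo-5,7b-dimethyl-2-oxo-1,7b-dihydrocyclopropa[c]chromene-1a(2H)-carboxylate | Cc1cc2c(cc1Br)[C@]1(C)C[C@]1(C(=O)OC(C)(C)C)C(=O)O2 | intermediate
8 | bromomagnesium enolate of tert-butyl (4S)-6-bromo-4-(but-3-yn-1-yl)-4,7-dimethyl-2-oxochromane-3-carboxylate | Cc1cc2c(cc1Br)[C@](C)(CCC#C)C(C(=O)O2)=C(O[Mg]Br)OC(C)(C)C | intermediate
9 | tert-butyl (4S)-3,6-dibromo-4-(but-3-yn-1-yl)-4,7-dimethyl-2-oxochromane-3-carboxylate (C3 epimers) | Cc1cc2c(cc1Br)[C@](C)(CCC#C)C(Br)(C(=O)O2)C(=O)OC(C)(C)C | intermediate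
10 | tert-butyl (3E,3aR,9bS)-8-bromo-3-(bromomethylidene)-7,9b-dimethyl-4-oxo-1,2,3,9b-tetrahydrocyclopenta[c]chromene-3a(4H)-carboxylate | Cc1cc2c(cc1Br)[C@]1(C)CC/C(=C\Br)[C@]1(C(=O)OC(C)(C)C)C(=O)O2 | intermediate
11 | (3E,3aR,9bS)-8-bromo-3-(bromomethylidene)-7,9b-dimethyl-4-oxo-1,2,3,9b-tetrahydrocyclopenta[c]chromene-3a(4H)-carboxylic acid | Cc1cc2c(cc1Br)[C@]1(C)CC/C(=C\Br)[C@]1(C(=O)O)C(=O)O2 | intermediate
12 | (3E,3aR,9bR)-8-bromo-3-(bromomethylidene)-7,9b-dimethyl-2,3,3a,9b-tetrahydrocyclopenta[c]chromen-4(1H)-one | Cc1cc2c(cc1Br)[C@]1(C)CC/C(=C\Br)[C@@H]1C(=O)O2 | intermediate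
13 | {4-bromo-2-[(1R,2R,3E)-3-(bromomethylidene)-1,2-dimethylcyclopentyl]-5-methylphenoxy}(triethyl)silane | Cc1cc(O[Si](CC)(CC)CC)c([C@]2(C)CC/C(=C\Br)[C@@H]2C)cc1Br | intermediate
14 | 4-bromo-2-[(1R,2R,3E)-3-(bromomethylidene)-1,2-dimethylcyclopentyl]-5-methylphenol | Cc1cc(O)c([C@]2(C)CC/C(=C\Br)[C@@H]2C)cc1Br | target

Total steps: 8. Longest linear sequence: 8 steps (1 to 14).

**Steps most likely to fail**

Step 6, the step labelled as a proposed new method, is the riskiest. The ring opening may stall, the allenyl instead of the propargyl terminus may be transferred, and the bromine transfer may give an E/Z mixture. The fallback uses known chemistry and sets out from 7. MgI2 in THF followed by AcOH should open the cyclopropane at its CH2 group to tert-butyl (4R)-6-bromo-4-(iodomethyl)-4,7-dimethyl-2-oxochromane-3-carboxylate F1. Radical propargylation with tributyl(propa-1,2-dienyl)stannane and AIBN in benzene at 80 °C should give tert-butyl (4R)-6-bromo-4-(but-3-yn-1-yl)-4,7-dimethyl-2-oxochromane-3-carboxylate F2. NBS with catalytic AgNO3 in acetone should give tert-butyl (4R)-6-bromo-4-(4-bromobut-3-yn-1-yl)-4,7-dimethyl-2-oxochromane-3-carboxylate F3. A Conia-ene cyclisation catalysed by In(NTf2)3 in toluene at 80 °C, a syn addition of C–H across the bromoalkyne, should then return to 10 with the E geometry fixed by the mechanism. In this fallback the two ring bonds are made in separate operations.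

Step 5 may suffer from poor facial selectivity of the carbene addition, or from carbene dimerisation. As a fallback from 6, Rh2(esp)2 in CH2Cl2 should give racemic tert-butyl 6-bromo-5,7b-dimethyl-2-oxo-1,7b-dihydrocyclopropa[c]chromene-1a(2H)-carboxylate F4, which preparative chromatography on a chiral stationary phase should resolve to 7.

Step 8 may suffer from ionisation next to the tertiary allylic C2 (hydride shift) or from hydrosilylation of the alkene during the exhaustive reduction. As a fallback from 12, iBu2AlH in CH2Cl2 at −78 °C should give the lactol (3E,3aR,9bR)-8-bromo-3-(bromomethylidene)-7,9b-dimethyl-1,2,3,3a,4,9b-hexahydrocyclopenta[c]chromen-4-ol F5. Tosylhydrazide in MeOH should convert it into the open-chain hydrazone N'-{[(1R,2R,5E)-2-(5-bromo-2-hydroxy-4-methylphenyl)-5-(bromomethylidene)-2-methylcyclopentyl]methylidene}-4-methylbenzenesulfonohydrazide F6. Catecholborane followed by NaOAc·3H2O should reduce the hydrazone carbon to the methyl group and arrive at 14.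

Further compounds
F1 | step 6 | tert-butyl (4R)-6-bromo-4-(iodomethyl)-4,7-dimethyl-2-oxochromane-3-carboxylate | Cc1cc2c(cc1Br)[C@](C)(CI)C(C(=O)O2)C(=O)OC(C)(C)C
F2 | step 6 | tert-butyl (4R)-6-bromo-4-(but-3-yn-1-yl)-4,7-dimethyl-2-oxochromane-3-carboxylate | Cc1cc2c(cc1Br)[C@](C)(CCC#C)C(C(=O)O2)C(=O)OC(C)(C)C
F3 | step 6 | tert-butyl (4R)-6-bromo-4-(4-bromobut-3-yn-1-yl)-4,7-dimethyl-2-oxochromane-3-carboxylate | Cc1cc2c(cc1Br)[C@](C)(CCC#CBr)C(C(=O)O2)C(=O)OC(C)(C)C
F4 | step 5 | racemic tert-butyl 6-bromo-5,7b-dimethyl-2-oxo-1,7b-dihydrocyclopropa[c]chromene-1a(2H)-carboxylate | Cc1cc2c(cc1Br)C1(C)CC1(C(=O)OC(C)(C)C)C(=O)O2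
F5 | step 8 | (3E,3aR,9bR)-8-bromo-3-(bromomethylidene)-7,9b-dimethyl-1,2,3,3a,4,9b-hexahydrocyclopenta[c]chromen-4-ol | Cc1cc2c(cc1Br)[C@]1(C)CC/C(=C\Br)[C@@H]1C(O)O2
F6 | step 8 | N'-{[(1R,2R,5E)-2-(5-bromo-2-hydroxy-4-methylphenyl)-5-(bromomethylidene)-2-methylcyclopentyl]methylidene}-4-methylbenzenesulfonohydrazide | Cc1cc(O)c(cc1Br)[C@]1(C)CC/C(=C\Br)[C@@H]1C=NNS(=O)(=O)c1ccc(C)cc1
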